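Everything rests on cutting ring A at C4a–C5 and C8–C8a. In ring A (C4a, C5, C6, C7, C8, C8a) no two oxygens are alike: C8a holds the pyran oxygen O1, C5 a free hydroxyl, C7 an ester, and the lone carbon branch, C4 on C4a, has an oxygenated carbon on either side and the third one opposite. A Danheiser benzannulation of a 3-alkoxycyclobutenone with a silyloxyalkyne produces this very pattern, so one thermal operation builds the arene and hands over its oxygens as OH, OTIPS and O-allyl. The precursor is an acyclic TIPS ynol ether already carrying ring B, C2 and C3, both stereocentres set by an Evans glycolate aldol.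

Key step: step 10

Assumption: the catechol monoester of 36 is taken to keep its galloyl group on O3' as long as no base is present, so everything after step 15 is run neutral or faintly acidic. Flavan numbering (O1, C2, C3, C4, C4a, C5 to C8, C8a, primes for ring B) is used for all intermediates.

Step 1
Reactants: 1 4-(benzyloxy)-3-hydroxybenzaldehyde
Product: 2 3-(allyloxy)-4-(benzyloxy)benzaldehyde
Conditions: allyl bromide, K2CO3, DMF, rt
Reagents that add atoms: allyl bromide C=CCBr
Why: Williamson etherification of the only free phenol tags the future 3'-ester oxygen with a group that zerovalent palladium removes later without touching benzyl ethers.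

Step 2
Reactants: 3 (R)-4-benzyl-1,3-oxazolidin-2-one; 4 (benzyloxy)acetyl chloride
Product: 6 (R)-4-benzyl-3-[(benzyloxy)acetyl]-1,3-oxazolidin-2-one, via N-lithio oxazolidinone 5 (not isolated)
Conditions: n-BuLi, THF, −78 °C; then 4, −78 → 0 °C
Reagents that add atoms: none
Why: N-acylation of the lithiated carbamate by an acid chloride is the standard loading of an Evans auxiliary and leaves its stereocentre untouched.

Step 3
Reactants: 6 (R)-4-benzyl-3-[(benzyloxy)acetyl]-1,3-oxazolidin-2-one; 2 3-(allyloxy)-4-(benzyloxy)benzaldehyde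
Product: 9 (R)-4-benzyl-3-{(2R,3S)-3-[3-(allyloxy)-4-(benzyloxy)phenyl]-2-(benzyloxy)-3-hydroxypropanoyl}-1,3-oxazolidin-2-one, via boron enolate 7 (not isolated), via boron aldolate 8 (not isolated)
Conditions: Bu2BOTf, Et3N, CH2Cl2, −78 → 0 °C; 2, −78 → 0 °C; then pH 7 buffer, MeOH, 30% H2O2, 0 °C
Reagents that add atoms: none
Why: Evans syn aldol, in which the (Z)-boron enolate reacts through a chair Zimmerman–Traxler transition state on the face away from the benzyl group of the (R)-auxiliary, setting (2R,3S), that is the final configuration at flavan C3 and an S carbinol at flavan C2.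

Step 4
Reactants: 9 syn aldol adduct
Product: 10 (R)-4-benzyl-3-{(2R,3S)-3-[3-(allyloxy)-4-(benzyloxy)phenyl]-2-(benzyloxy)-3-[(tert-butyldimethylsilyl)oxy]propanoyl}-1,3-oxazolidin-2-one
Conditions: TBSOTf, 2,6-lutidine, CH2Cl2, 0 °C
Reagents that add atoms: tert-butyldimethylsilyl triflate CC(C)(C)[Si](C)(C)OS(=O)(=O)C(F)(F)F
Why: O-silylation with a silyl triflate and a hindered pyridine is fast and too weakly basic for retro-aldol, and it parks the benzylic oxygen until ring closure.

Step 5
Reactants: 10 silylated aldol imide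
Product: 11 (2S,3S)-3-[3-(allyloxy)-4-(benzyloxy)phenyl]-2-(benzyloxy)-3-[(tert-butyldimethylsilyl)oxy]propan-1-ol
Conditions: LiBH4, MeOH (1.1 equiv), THF, 0 °C
Reagents that add atoms: none
Why: Reductive cleavage of an N-acyloxazolidinone by LiBH4 attacks the exocyclic carbonyl, releases the auxiliary for reuse and disturbs neither stereocentre (the R to S change at the benzyloxy carbon is only a priority effect).

Step 6
Reactants: 11 primary alcohol
Product: 12 (2S,3S)-3-[3-(allyloxy)-4-(benzyloxy)phenyl]-2-(benzyloxy)-3-[(tert-butyldimethylsilyl)oxy]propyl trifluoromethanesulfonate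
Conditions: Tf2O, 2,6-lutidine, CH2Cl2, −78 °C; cold aqueous wash, used at once
Reagents that add atoms: triflic anhydride O=S(=O)(OS(=O)(=O)C(F)(F)F)C(F)(F)F
Why: Sulfonylation of the unhindered primary alcohol at low temperature gives a leaving group reactive enough for acetylide alkylation well below the temperature at which neighbouring ether oxygens interfere.

Step 7
Reactants: 12 primary triflate; 13 ethynyltrimethylsilane
Product: 16 (1S,2S)-1-[3-(allyloxy)-4-(benzyloxy)phenyl]-2-(benzyloxy)-1-[(tert-butyldimethylsilyl)oxy]pent-4-yne, via lithium trimethylsilylacetylide 14 (not isolated), via silyl-capped alkyne 15 (not isolated)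
Conditions: 13, n-BuLi, THF, −78 °C; 12, DMPU, −78 → −20 °C; then MeOH, K2CO3, rt
Reagents that add atoms: none
Why: SN2 alkylation of a lithium acetylide by a primary triflate in THF/DMPU installs C4a and C8a, and carbonate methanolysis in the same flask strips only the C-silyl group because the alkyl TBS ether tolerates it.

Step 8
Reactants: 16 terminal alkyne
Product: 19 (1S,2S)-1-[3-(allyloxy)-4-(benzyloxy)phenyl]-2-(benzyloxy)-1-[(tert-butyldimethylsilyl)oxy]-5-[(triisopropylsilyl)oxy]pent-4-yne, via lithium acetylide 17 (not isolated), via lithium ynolate 18 (not isolated)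
Conditions: n-BuLi (1.0 equiv), THF, −78 °C; LiOOt-Bu (from t-BuOOH and LiN(SiMe3)2, THF, −78 °C), −78 → 0 °C; then TIPSOTf, −78 → 0 °C
Reagents that add atoms: tert-butyl hydroperoxide CC(C)(C)OO; triisopropylsilyl triflate CC(C)[Si](OS(=O)(=O)C(F)(F)F)(C(C)C)C(C)C
Why: Acetylide oxidation by lithium tert-butyl peroxide (carbon attack on the O–O bond) gives the ynolate, which the bulky silyl triflate traps on oxygen rather than carbon, the established one-flask conversion of terminal alkynes into triisopropylsilyl ynol ethers.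

Step 9
Reactants: 20 3-ethoxycyclobut-2-en-1-one
Product: 22 3-(allyloxy)cyclobut-2-en-1-one, via mixed ketal 21 (not isolated)
Conditions: allyl alcohol (solvent), camphorsulfonic acid (5 mol %), 4 Å sieves, rt → 35 °C, volatiles stripped and recharged once; Et3N quench
Reagents that add atoms: allyl alcohol C=CCO
Why: Acid-catalysed alkoxy exchange of a vinylogous ester by addition–elimination at C3, the way β-alkoxyenones and squarate esters swap alkoxy groups, is driven by excess allyl alcohol and is run near room temperature so that the ring does not open and the fragile free 1,3-dione is never handled.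

Step 10
Reactants: 19 TIPS ynol ether; 22 3-(allyloxy)cyclobut-2-en-1-one
Product: 27 5-(allyloxy)-2-{(2S,3S)-3-[3-(allyloxy)-4-(benzyloxy)phenyl]-2-(benzyloxy)-3-[(tert-butyldimethylsilyl)oxy]propyl}-3-[(triisopropylsilyl)oxy]phenol, via vinylketene 23 (not isolated), via vinylcyclobutenone 24 (not isolated), via dienylketene 25 (not isolated), via cyclohexadienone 26 (not isolated)
Conditions: 22 (1.5 equiv, in portions), toluene (0.5 M in 19), 80 → 110 °C, sealed tube, argon
Reagents that add atoms: none
Why: Danheiser benzannulation, a four-stage pericyclic cascade: conrotatory 4-electron opening of 22 (C1–C4 bond) gives vinylketene 23, and the chain-bearing, nucleophilic alkyne carbon of 19 bonds to the ketene carbonyl carbon in a [2+2] cycloaddition that makes C4a–C5 and C8–C8a and gives 24. A second 4-electron opening breaks the former C1–C2 bond of the cyclobutenone to give dienylketene 25, and ring A closes by disrotatory 6-electron electrocyclisation (C5–C6) to dienone 26, which tautomerises to phenol 27; cyclobutenone C1, C2, C3 and C4 thus become C5, C8, C7 and C6 and the alkyne supplies C4a and C8a. The closest known reaction is the same annulation of 3-alkylcyclobutenones with trialkylsilyloxyalkynes to resorcinol monosilyl ethers, the only change being that the C3 substituent, a bystander in every bond-forming event, is alkoxy. No lasting stereocentre is formed (the sp3 ring carbon of 24 is erased on reopening), and C2 and C3 experience nothing but neutral heat. The regiochemistry needed, C4 between OH on C5 and OTIPS on C8a and opposite O-allyl on C7, follows from the polarity match of ynol ether and ketene. The chemoselectivity needed, alkyne before the allyl alkenes and before the new phenol, rests on the much higher nucleophilicity of the silyloxyalkyne, the hindered position of the phenol, portionwise feeding of 22 and a temperature far below that of aryl allyl ether Claisen rearrangement.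

Step 11
Reactants: 27 ring A phenol
Product: 28 benzyl ether of 27, namely 5-(allyloxy)-1-(benzyloxy)-2-{(2S,3S)-3-[3-(allyloxy)-4-(benzyloxy)phenyl]-2-(benzyloxy)-3-[(tert-butyldimethylsilyl)oxy]propyl}-3-[(triisopropylsilyl)oxy]benzene
Conditions: BnBr, K2CO3 (anhydrous), DMF, rt
Reagents that add atoms: benzyl bromide BrCc1ccccc1
Why: Williamson benzylation of the single free phenol fixes the C5 oxygen as a hydrogenolysable ether, while the bulky aryl TIPS ether, further shielded by the ortho side chain, tolerates dry carbonate.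

Step 12
Reactants: 28 fully protected open-chain compound
Product: 29 5-(allyloxy)-3-(benzyloxy)-2-{(2S,3S)-3-[3-(allyloxy)-4-(benzyloxy)phenyl]-2-(benzyloxy)-3-hydroxypropyl}phenol
Conditions: Bu4NF (2.5 equiv), THF, 0 °C → rt
Reagents that add atoms: none
Why: Fluoride desilylation frees the C8a phenol and the benzylic alcohol in one flask, benzyl and allyl ethers being inert and ring B unable to form a quinone methide because O4' is alkylated.

Step 13
Reactants: 29 phenol alcohol
Product: 31 (2R,3S)-7,3'-di-O-allyl-3,5,4'-tri-O-benzylcatechin, via alkoxyphosphonium phenoxide 30 (not isolated)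
Conditions: PPh3, DIAD, THF (0.02 M), 0 °C → rt
Reagents that add atoms: none
Why: Intramolecular Mitsunobu etherification, in which the benzylic oxygen is activated as oxyphosphonium 30 and displaced by the C8a phenoxide in a 6-exo-tet SN2 closure with inversion, turns C2 from S into R and the syn chain into the 2,3-trans flavan while C3 is a spectator.

Step 14
Reactants: 31 diallyl tribenzyl catechin
Product: 32 (2R,3S)-3,5,4'-tri-O-benzylcatechin (free 7-OH and 3'-OH)
Conditions: Pd(PPh3)4 (5 mol %), morpholine, THF, rt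
Reagents that add atoms: none
Why: Tsuji–Trost-type deallylation, in which zerovalent palladium ionises both aryl allyl ethers to π-allyl complexes that morpholine intercepts, exposes exactly the two oxygens to be esterified and leaves benzyl ethers alone.

Step 15
Reactants: 32 tribenzyl catechin; 33 3,4,5-tris(benzyloxy)benzoic acid
Product: 35 (2R,3S)-3,5,4'-tri-O-benzylcatechin 7,3'-bis[3,4,5-tris(benzyloxy)benzoate], via O-acylisourea 34 (not isolated)
Conditions: 33 (2.5 equiv), DCC, DMAP, CH2Cl2, 0 °C → rt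
Reagents that add atoms: none
Why: Steglich esterification acylates the only two hydroxyl groups present, so site selectivity is built in, no separate acid chloride step is needed, and acyl migration is impossible because O4' is still benzylated.

Step 16
Reactants: 35 nona-O-benzyl digallate
Product: 36 (2R,3S)-catechin 7,3'-di-O-gallate
Conditions: H2 (1 atm), Pd(OH)2/C, THF/EtOAc (1:1), AcOH (0.5 vol %), rt; filtration, purification with acidified eluent
Reagents that add atoms: none
Why: Catalytic hydrogenolysis removes all nine benzyl ethers under conditions long used for flavan-3-ol gallates, and a non-nucleophilic, faintly acidic medium avoids solvolysis of the aryl esters and 3' to 4' galloyl migration.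

Compound list
1 | 4-(benzyloxy)-3-hydroxybenzaldehyde | O=Cc1ccc(OCc2ccccc2)c(O)c1 | starting material
2 | 3-(allyloxy)-4-(benzyloxy)benzaldehyde | O=Cc1ccc(OCc2ccccc2)c(OCC=C)c1 | intermediate
3 | (R)-4-benzyl-1,3-oxazolidin-2-one | O=C1N[C@H](Cc2ccccc2)CO1 | starting material
4 | (benzyloxy)acetyl chloride | O=C(Cl)COCc1ccccc1 | starting material
5 | N-lithio-(R)-4-benzyl-1,3-oxazolidin-2-one | [Li]N1C(=O)OC[C@H]1Cc1ccccc1 | intermediate
6 | (R)-4-benzyl-3-[(benzyloxy)acetyl]-1,3-oxazolidin-2-one | O=C(COCc1ccccc1)N1C(=O)OC[C@H]1Cc1ccccc1 | intermediate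
7 | (Z)-dibutylboron enolate of 6 | CCCCB(CCCC)O/C(=C\OCc1ccccc1)N1C(=O)OC[C@H]1Cc1ccccc1 | intermediate
8 | O-dibutylboryl aldolate of 9 | CCCCB(CCCC)O[C@@H](c1ccc(OCc2ccccc2)c(OCC=C)c1)[C@@H](OCc1ccccc1)C(=O)N1C(=O)OC[C@H]1Cc1ccccc1 | intermediate
9 | (R)-4-benzyl-3-{(2R,3S)-3-[3-(allyloxy)-4-(benzyloxy)phenyl]-2-(benzyloxy)-3-hydroxypropanoyl}-1,3-oxazolidin-2-one | O[C@@H](c1ccc(OCc2ccccc2)c(OCC=C)c1)[C@@H](OCc1ccccc1)C(=O)N1C(=O)OC[C@H]1Cc1ccccc1 | intermediate
10 | O-TBS ether of 9, (2R,3S) | CC(C)(C)[Si](C)(C)O[C@@H](c1ccc(OCc2ccccc2)c(OCC=C)c1)[C@@H](OCc1ccccc1)C(=O)N1C(=O)OC[C@H]1Cc1ccccc1 | intermediate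
11 | (2S,3S)-3-[3-(allyloxy)-4-(benzyloxy)phenyl]-2-(benzyloxy)-3-(TBS-oxy)propan-1-ol | CC(C)(C)[Si](C)(C)O[C@@H](c1ccc(OCc2ccccc2)c(OCC=C)c1)[C@@H](OCc1ccccc1)CO | intermediate
12 | triflate of 11, (2S,3S) | CC(C)(C)[Si](C)(C)O[C@@H](c1ccc(OCc2ccccc2)c(OCC=C)c1)[C@@H](OCc1ccccc1)COS(=O)(=O)C(F)(F)F | intermediate
13 | ethynyltrimethylsilane | C#C[Si](C)(C)C | starting material
14 | lithium (trimethylsilyl)acetylide | [Li]C#C[Si](C)(C)C | intermediate
15 | (1S,2S)-1-aryl-2-(benzyloxy)-1-(TBS-oxy)-5-(trimethylsilyl)pent-4-yne | CC(C)(C)[Si](C)(C)O[C@@H](c1ccc(OCc2ccccc2)c(OCC=C)c1)[C@@H](OCc1ccccc1)CC#C[Si](C)(C)C | intermediate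
16 | (1S,2S)-1-[3-(allyloxy)-4-(benzyloxy)phenyl]-2-(benzyloxy)-1-(TBS-oxy)pent-4-yne | CC(C)(C)[Si](C)(C)O[C@@H](c1ccc(OCc2ccccc2)c(OCC=C)c1)[C@@H](OCc1ccccc1)CC#C | intermediate
17 | lithium acetylide of 16 | CC(C)(C)[Si](C)(C)O[C@@H](c1ccc(OCc2ccccc2)c(OCC=C)c1)[C@@H](OCc1ccccc1)CC#C[Li] | intermediate
18 | lithium ynolate from 17 | CC(C)(C)[Si](C)(C)O[C@@H](c1ccc(OCc2ccccc2)c(OCC=C)c1)[C@@H](OCc1ccccc1)CC#CO[Li] | intermediate
19 | (1S,2S)-1-aryl-2-(benzyloxy)-1-(TBS-oxy)-5-(TIPS-oxy)pent-4-yne | CC(C)(C)[Si](C)(C)O[C@@H](c1ccc(OCc2ccccc2)c(OCC=C)c1)[C@@H](OCc1ccccc1)CC#CO[Si](C(C)C)(C(C)C)C(C)C | intermediate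
20 | 3-ethoxycyclobut-2-en-1-one | CCOC1=CC(=O)C1 | starting material
21 | 3-(allyloxy)-3-ethoxycyclobutan-1-one | CCOC1(OCC=C)CC(=O)C1 | intermediate
22 | 3-(allyloxy)cyclobut-2-en-1-one | C=CCOC1=CC(=O)C1 | intermediate
23 | 3-(allyloxy)buta-1,3-dien-1-one | C=CCOC(=C)C=C=O | intermediate
24 | 4-[1-(allyloxy)vinyl]-2-[(2S,3S)-side chain]-3-(TIPS-oxy)cyclobut-2-en-1-one, epimers at ring C4 | CC(C)(C)[Si](C)(C)O[C@@H](c1ccc(OCc2ccccc2)c(OCC=C)c1)[C@@H](OCc1ccccc1)CC1=C(O[Si](C(C)C)(C(C)C)C(C)C)C(C(=C)OCC=C)C1=O | intermediate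
25 | (3E)-5-(allyloxy)-2-[(2S,3S)-side chain]-3-(TIPS-oxy)hexa-1,3,5-trien-1-one | CC(C)(C)[Si](C)(C)O[C@@H](c1ccc(OCc2ccccc2)c(OCC=C)c1)[C@@H](OCc1ccccc1)CC(=C=O)/C(O[Si](C(C)C)(C(C)C)C(C)C)=C\C(=C)OCC=C | intermediate
26 | 5-(allyloxy)-2-[(2S,3S)-side chain]-3-(TIPS-oxy)cyclohexa-2,4-dien-1-one | CC(C)(C)[Si](C)(C)O[C@@H](c1ccc(OCc2ccccc2)c(OCC=C)c1)[C@@H](OCc1ccccc1)CC1=C(O[Si](C(C)C)(C(C)C)C(C)C)C=C(OCC=C)CC1=O | intermediate
27 | 5-(allyloxy)-2-{(2S,3S)-3-[3-(allyloxy)-4-(benzyloxy)phenyl]-2-(benzyloxy)-3-(TBS-oxy)propyl}-3-(TIPS-oxy)phenol | CC(C)(C)[Si](C)(C)O[C@@H](c1ccc(OCc2ccccc2)c(OCC=C)c1)[C@@H](OCc1ccccc1)Cc1c(O)cc(OCC=C)cc1O[Si](C(C)C)(C(C)C)C(C)C | intermediate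
28 | O-benzyl ether of 27 | CC(C)(C)[Si](C)(C)O[C@@H](c1ccc(OCc2ccccc2)c(OCC=C)c1)[C@@H](OCc1ccccc1)Cc1c(OCc2ccccc2)cc(OCC=C)cc1O[Si](C(C)C)(C(C)C)C(C)C | intermediate
29 | 5-(allyloxy)-3-(benzyloxy)-2-{(2S,3S)-3-[3-(allyloxy)-4-(benzyloxy)phenyl]-2-(benzyloxy)-3-hydroxypropyl}phenol | O[C@@H](c1ccc(OCc2ccccc2)c(OCC=C)c1)[C@@H](OCc1ccccc1)Cc1c(OCc2ccccc2)cc(OCC=C)cc1O | intermediate
30 | triphenylphosphonium ether of the benzylic oxygen of 29, phenoxide zwitterion | c1ccccc1[P+](c1ccccc1)(c1ccccc1)O[C@@H](c1ccc(OCc2ccccc2)c(OCC=C)c1)[C@@H](OCc1ccccc1)Cc1c(OCc2ccccc2)cc(OCC=C)cc1[O-] | intermediate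
31 | (2R,3S)-7,3'-di-O-allyl-3,5,4'-tri-O-benzylcatechin | C=CCOc1cc(OCc2ccccc2)c2c(c1)O[C@H](c1ccc(OCc3ccccc3)c(OCC=C)c1)[C@@H](OCc1ccccc1)C2 | intermediate
32 | (2R,3S)-3,5,4'-tri-O-benzylcatechin | Oc1cc(OCc2ccccc2)c2c(c1)O[C@H](c1ccc(OCc3ccccc3)c(O)c1)[C@@H](OCc1ccccc1)C2 | intermediate
33 | 3,4,5-tris(benzyloxy)benzoic acid | O=C(O)c1cc(OCc2ccccc2)c(OCc2ccccc2)c(OCc2ccccc2)c1 | starting material
34 | O-[3,4,5-tris(benzyloxy)benzoyl]-N,N'-dicyclohexylisourea | O=C(OC(=NC1CCCCC1)NC1CCCCC1)c1cc(OCc2ccccc2)c(OCc2ccccc2)c(OCc2ccccc2)c1 | intermediate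
35 | (2R,3S)-3,5,4'-tri-O-benzylcatechin 7,3'-bis[3,4,5-tris(benzyloxy)benzoate] | O=C(Oc1cc(OCc2ccccc2)c2c(c1)O[C@H](c1ccc(OCc3ccccc3)c(OC(=O)c3cc(OCc4ccccc4)c(OCc4ccccc4)c(OCc4ccccc4)c3)c1)[C@@H](OCc1ccccc1)C2)c1cc(OCc2ccccc2)c(OCc2ccccc2)c(OCc2ccccc2)c1 | intermediate
36 | (2R,3S)-catechin 7,3'-di-O-gallate | O=C(Oc1cc(O)c2c(c1)O[C@H](c1ccc(O)c(OC(=O)c3cc(O)c(O)c(O)c3)c1)[C@@H](O)C2)c1cc(O)c(O)c(O)c1 | target

Total step count: 16. Longest linear sequence: 14 steps (1 → 2 → 9 → 10 → 11 → 12 → 16 → 19 → 27 → 28 → 29 → 31 → 32 → 35 → 36; the branch from 4 is equally long).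

Steps most likely to fail

(a) Step 10.
- What may go wrong: the donor-stabilised four-membered ring may open too slowly, so that long heating erodes the ynol ether. The vinylketene may also be diverted by its own allyl alkene, by dimerisation or by O-acylation of the phenol as it forms.
- Fallback, from 19 and back at 27: the ketene is generated without any ring opening.
- Ethyl but-2-ynoate is stirred in allyl alcohol with catalytic NaH (alkoxide conjugate addition plus transesterification) to give allyl (E)-3-(allyloxy)but-2-enoate F1.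
- LiOH in aqueous THF then gives (E)-3-(allyloxy)but-2-enoic acid F2, and (COCl)2 with catalytic DMF gives (E)-3-(allyloxy)but-2-enoyl chloride F3.
- Slow addition of F3 to 19 and Et3N in toluene at room temperature causes 1,4-dehydrochlorination to 23, a standard entry to vinylketenes. Ketenes made from acid chlorides are known to add to silyloxyalkynes to give 3-silyloxycyclobutenones.
- Compound 24 formed this way needs only the easier second opening (about 80 °C) to run through 25 and 26 to 27.

(b) Step 9.
- What may go wrong: the alcohol may cleave the strained ring solvolytically, or the exchange may stall short of completion and carry ethoxy material into the key step.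
- Fallback, from 20 and back at 22: cold dilute aqueous HCl hydrolyses the enol ether to cyclobutane-1,3-dione F4, a strongly acidic enol.
- F4 is taken at once into a Mitsunobu O-alkylation with allyl alcohol (PPh3, DIAD, THF, 0 °C). This reaction is irreversible and neutral and is known to alkylate cyclic 1,3-diones and tetronic acids on oxygen.

(c) Step 13.
- What may go wrong: the activated, p-alkoxy-stabilised benzylic centre may ionise before displacement, with leakage of stereospecificity or proton loss towards the enol ether.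
- Fallback, from 29 and back at 31, with no new compound (F0): the stereospecific displacement is given up in favour of substrate control.
- Catalytic camphorsulfonic acid in CH2Cl2 at 0 °C generates the benzylic cation deliberately, and the C8a phenol closes the ring through a half-chair with the aryl and benzyloxy groups pseudo-equatorial. This is the course taken by classical acid cyclisations of 1,3-diarylpropane-1,2-diols to 2,3-trans flavan-3-ols.
- Since C3 is fixed, any stereochemical leakage costs material through a separable diastereomer and does not lower enantiopurity.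

Further compounds
F1 | step 10 | allyl (E)-3-(allyloxy)but-2-enoate | C=CCOC(=O)/C=C(\C)OCC=C
F2 | step 10 | (E)-3-(allyloxy)but-2-enoic acid | OC(=O)/C=C(\C)OCC=C
F3 | step 10 | (E)-3-(allyloxy)but-2-enoyl chloride | ClC(=O)/C=C(\C)OCC=C
F4 | step 9 | cyclobutane-1,3-dione | O=C1CC(=O)C1
F0 | step 13 | none | none
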